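I had no rate constants to begin with, just two runs, so I asked them where open intermediate stops rising.

| flask | substrate | partner | protic impurity | temperature | remark | time |
|---|---|---|---|---|---|---|
| dusk | 0.80 M | 1.2 M | 0.40 M | 78 °C | run made earlier |  |
| midnight | 0.80 M | 1.2 M | 1.6 M | 94 °C | run made earlier |  |
| epsilon | 0.80 M | 1.20 M | 0.800 M | 70 °C |  | 12 min |
| theta | 0.80 M | 1.20 M | 0.800 M |  | at 100 °C until 2.5 min, from then on at 70 °C | 12 min |
| alpha | 0.80 M | 1.20 M | 0.800 M | 100 °C |  | 12 min |
| gamma | 0.80 M | 1.20 M | 0.800 M | 85 °C |  | 12 min |

| run | time / min | open intermediate / % | target / % |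
|---|---|---|---|
| dusk | 0.833 | 14.8 | 0.6 |
| dusk | 2.00 | 22.9 | 5.2 |
| dusk | 4.00 | 20.3 | 18.4 |
| dusk | 6.00 | 14.3 | 31.6 |
| dusk | 8.00 | 10.1 | 41.0 |
| dusk | 12.0 | 3.9 | 51.3 |
| dusk | 15.0 | 2.7 | 55.5 |
| midnight | 0.333 | 20.4 | 1.3 |
| midnight | 0.667 | 24.5 | 8.5 |
| midnight | 0.833 | 24.0 | 11.8 |
| midnight | 1.33 | 17.8 | 24.0 |
| midnight | 2.00 | 11.4 | 35.3 |
| midnight | 3.00 | 5.2 | 43.9 |
| midnight | 5.00 | 0.8 | 49.8 |

(standard deviation of a reading: 0.3 percentage points)

1. which flask leads in amount of open intermediate, in percent of the substrate charged ("all alike" within 1.5 percentage points) (epsilon / theta / alpha / gamma / all alike)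
2. how much open intermediate is there at the end, in percent of the substrate charged: epsilon
3. how much open intermediate is there at the end, in percent of the substrate charged: theta
4. how much open intermediate is there at the end, in percent of the substrate charged: alpha
5. how much open intermediate is there at the end, in percent of the substrate charged: gamma



At its peak, open intermediate is made as fast as it is used; after that crossing, the loss leads. The top reading stood at 2.00 min in dusk and at 0.667 min in midnight, a factor of 3.00 between 78 °C and 94 °C. That factor also carried the change of protic impurity, which I could not separate from temperature. I spread it evenly over the degrees to get a peak time for each temperature.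

Epsilon: peak at 3.46 min, count 3.46

Gamma: peak at 1.24 min, count 9.70

Alpha: peak at 0.442 min, count 27.2

Theta: 2.5 min on the hot peak time, the rest on the cold one, count 8.40

This peak count, the time run divided by the peak time at that temperature, is a reduced time.

Was one number enough? At count 3.00, dusk read 14.3 % and midnight 11.4 %, a gap of 2.9 percentage points, so the count ranks flasks better than it gives amounts. Epsilon, past its peak, had the smallest count. It fell between dusk's readings at 6.00 min and 8.00 min, so I reckoned about 12.2 %. The other flasks had passed dusk's last count of 7.50, so I put them under 2.7 %.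

The forecast named epsilon, with 14 %, 1.4 %, 0.03 % and 0.8 % for epsilon, theta, alpha and gamma, noting: “Temperature and impurity are confounded between the two runs.”

The simulation gave epsilon the lead with 14.7 %, against 0.473 % for theta, 0 % for alpha and 0.545 % for gamma. At the end, epsilon still held 30.9 % of its substrate. Its amount stood 2.5 points above my reckoning, inside the gap, and above dusk's reading at count 3.00, so on dusk's readings epsilon stood short of that count, and my 3.46 ran ahead of it by an amount that the gap between the runs leaves open.

    2 open intermediate → homo product (k = 0.160 L mol⁻¹ min⁻¹, Ea = 59.0 kJ mol⁻¹)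
    open intermediate → decomposed reagent (k = 0.0650 min⁻¹, Ea = 111 kJ mol⁻¹)
    substrate → open intermediate (k = 0.0980 min⁻¹, Ea = 97.0 kJ mol⁻¹)
    open intermediate + second intermediate → target (k = 0.320 L mol⁻¹ min⁻¹, Ea = 74.0 kJ mol⁻¹)
    partner + protic impurity → quenched reagent (k = 0.0160 L mol⁻¹ min⁻¹, Ea = 83.0 kJ mol⁻¹)
    partner → second intermediate (k = 0.110 min⁻¹, Ea = 102 kJ mol⁻¹)
    (constants at 70 °C)

For the neighbour of alpha at 75 °C, the count becomes 4.88, which lies between dusk's readings at 8.00 min and 12.0 min, so between 10.1 % and 3.9 %. The computed flask gave 8.05 %.

Readings and results were generated by integration with constants of no real substance, noise included.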